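In the early minutes of the zeta run I read no target at 6.00 min, and from 12.0 min to 40.0 min it rose at an average of 1.34 mM min⁻¹ in c(target). The last stretch was slower, at 0.810 mM min⁻¹ against 1.64 mM min⁻¹ before it.

the same everywhere: gas 98 mM (held)

| charge | solid substrate | remark | time |
|---|---|---|---|
| zeta | 0.15 M | run made earlier |  |
| flask | 0.30 M |  | 3.0 h |

- zeta (time / min: target / %): 6.00: 0; 12.0: 5.6; 20.0: 11.7; 25.0: 18.8; 30.0: 25.3; 40.0: 30.7

(scatter of a reading: 1 percentage point)

- percentages count the solid substrate that a species holds: one side product counts as two
- solid, in amounts per volume of the solution: solid substrate
- at the start none of coupling partner is dissolved
- steps that have been proposed: solid substrate <-> dissolved substrate; dissolved substrate + coupling partner -> target; 2 dissolved substrate -> side product; gas <-> coupling partner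
- at the start none of the solid substrate is in solution

- amber: doubling the saturation concentration of gas, all else as stated
- red: doubling the dissolution coefficient of the solid substrate, all else as stated
- blue: doubling the transfer coefficient of the gas, all else as stated
- ochre: doubling the solubility of the solid substrate, all else as stated

1. amount of target at 3.0 h, in percent of the solid substrate charged
2. the change that raises the amount of target at 3.0 h, in percent of the solid substrate charged most ("none" if none brings more than 2 percentage points) (amber / red / blue / ochre / none)
3. amount of target at 3.0 h, in percent of the solid substrate charged, after amber

I reckoned the flask in two ways. The first held that target rate for the whole 3.0 h against the 0.30 M charged, which gave 80.7%. The second rested on a supposition that no reading shows: I took the solid substrate as the limiting reagent and spread the zeta charge over the time of the last reading, which gave a clearing rate of 3.75 mM min⁻¹. Dividing the target rate by this clearing rate gave 35.9%, and this is the quantity I carried, the target share, a selectivity in which time and charge both drop out. The two ways parted, and on that supposition the first cheats, because at that clearing rate the flask's charge lasts 80.0 min, less than the 3.0 h over which I had held the target rate, and the target rate held over that shorter time gives 35.7%, which is the same reckoning in other words. So I committed to about 35.9%.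

The forecast, which differs from my reckoning, gave 55%, with amber as the best change and 75% after it, on the ground that “Doubling the charge should barely change the absolute rate if gas supply limits”.

The flask gave 42.8% of target, less than the forecast, with 57.2% as side product and 0% of solid substrate; amber was best, at 58.3%, a gain of 15 percentage points against 11 points for blue.

    solid substrate ⇌ dissolved substrate, rate k1*(cs1 - [dissolved substrate]) while solid is left; crystals form when [dissolved substrate] > cs1 (solubility = 0.0610 M, k = 1.05 min⁻¹)
    dissolved substrate + coupling partner → target (k = 1.14 L mol⁻¹ min⁻¹)
    2 dissolved substrate → side product (k = 0.390 L mol⁻¹ min⁻¹)
    gas ⇌ coupling partner, rate k4*(csat - [coupling partner]) (kL = 0.0259 min⁻¹)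

My supposition did not hold for the zeta charge, whose target stood at 30.7% at its last reading and, with the time alone changed to 3.0 h, at 44.1%. The neighbouring flask held 0.51 M of solid substrate, and the same reckoning clears that charge in 136 min, less than the 3.0 h of that flask, with the target share unchanged at 35.9%. At 3.00 h that flask stood at 42.3% of target, close to the 42.8% of the first flask, with 57.6% as side product and 0.090% of its charge still there.

(The numbers in the tables come from a simulation from invented constants; scatter was added.)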